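**Retrosynthetic overview**
- The target comes from a C9-hydroxy α-ketol by a last esterification with (2E)-3-methylpent-2-enoic acid; the angelate is already on C3.
- Ring B is closed last, at C8–C9, by a carbene-catalysed intramolecular crossed acyloin of a 1,6-dialdehyde: C8 reacts as an acyl anion equivalent with the C9 aldehyde, so two carbonyl carbons are joined.
- The dialdehyde comes from a ring A ketone: C9 by methylenation and hydroboration, C8 by a formaldehyde ene reaction on a prenyl group, which also creates the isopropenyl group.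
- Ring A is formed first, from an aromatic ring: cuprate addition and enolate prenylation of (R)-4-silyloxy-2-methylcyclohexenone set C4 and C5 from C3.
- The enone comes from 4-methoxy-3-methylphenol by oxidative ketalisation, partial hydrogenation and CBS reduction, which is the source of absolute configuration.

Assumption: positions are cited in eremophilane numbering (ring A = C1–C5 and C10, C5 quaternary; ring B = C5–C10, C7 carries isopropenyl, C8 is the ketone), and 4-methoxy-3-methylphenol, prenyl bromide, angelic acid and (2E)-3-methylpent-2-enoic acid are bought as catalogue chemicals.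

**Route**

Step 1
Reactants: 1 4-methoxy-3-methylphenol
Product: 2 4,4-dimethoxy-3-methylcyclohexa-2,5-dien-1-one
Conditions: PhI(OAc)2 (1.1 equiv), MeOH, 0 °C
Reagents that add atoms: methanol (CO)
Why: oxidative dearomatisation of a para-methoxyphenol by trivalent iodine with methanol capture at C4 gives the quinone monoketal; no stereocentre is formed.

Step 2
Reactants: 2 4,4-dimethoxy-3-methylcyclohexa-2,5-dien-1-one
Product: 3 4,4-dimethoxy-3-methylcyclohex-2-en-1-one
Conditions: H2 (1 atm), RhCl(PPh3)3 (5 mol %), toluene, rt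
Reagents that add atoms: none
Why: homogeneous hydrogenation with RhCl(PPh3)3 saturates only the disubstituted double bond of the cross-conjugated dienone and leaves the methyl-bearing one, as with steroidal 1,4-dien-3-ones.

Step 3
Reactants: 3 4,4-dimethoxy-3-methylcyclohex-2-en-1-one
Product: 5 (4R)-4-hydroxy-2-methylcyclohex-2-en-1-one, via dimethyl ketal alcohol 4 (not isolated)
Conditions: (S)-1-methyl-3,3-diphenyltetrahydro-1H,3H-pyrrolo[1,2-c][1,3,2]oxazaborole (15 mol %), catecholborane, toluene, −78 °C; then MeOH; 1 M HCl, THF, 0 °C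
Reagents that add atoms: water (O)
Why: Corey–Bakshi–Shibata reduction delivers hydride to the enone carbonyl with the alkenyl arm as the large group to give the (R)-allylic alcohol, and the acidic work-up hydrolyses the allylic ketal so that the enone is transposed and the carbinol becomes C3 of the target.

Step 4
Reactants: 5 (4R)-4-hydroxy-2-methylcyclohex-2-en-1-one
Product: 6 (4R)-2-methyl-4-[(triethylsilyl)oxy]cyclohex-2-en-1-one
Conditions: Et3SiCl, imidazole, CH2Cl2, 0 °C
Reagents that add atoms: chlorotriethylsilane (CC[Si](Cl)(CC)CC)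
Why: silylation turns the γ-hydroxyl into a poor leaving group and a steric director for the cuprate step; the stereocentre is untouched.

Step 5
Reactants: 6 (4R)-2-methyl-4-[(triethylsilyl)oxy]cyclohex-2-en-1-one; 7 1-bromo-3-methylbut-2-ene
Product: 10 (2R,3R,4R)-4-hydroxy-2,3-dimethyl-2-(3-methylbut-2-en-1-yl)cyclohexan-1-one, via lithium enolate 8 (not isolated), via triethylsilyl ether ketone 9 (not isolated)
Conditions: Me2CuLi (from MeLi and CuI), Et2O, −78 → −20 °C; then 7, HMPA, −78 → 0 °C; then 1 M HCl, THF, rt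
Reagents that add atoms: lithium dimethylcuprate ([Li+].C[Cu-]C)
Why: conjugate addition of the cuprate anti to the silyloxy group sets C4, the regiodefined enolate is then C-alkylated by prenyl bromide anti to the new C4 methyl to set the quaternary C5 (three-component conjugate addition–enolate alkylation), and the acid work-up cleaves the silyl ether.

Step 6
Reactants: 10 (2R,3R,4R)-4-hydroxy-2,3-dimethyl-2-(3-methylbut-2-en-1-yl)cyclohexan-1-one
Product: 11 (1R,2R,3R)-2,3-dimethyl-4-methylidene-3-(3-methylbut-2-en-1-yl)cyclohexan-1-ol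
Conditions: Ph3P=CH2 (from Ph3PCH3Br, 4 equiv, and KOt-Bu, 3.8 equiv), toluene, 90 °C
Reagents that add atoms: methylenetriphenylphosphorane (C=P(c1ccccc1)(c1ccccc1)c1ccccc1)
Why: Wittig methylenation with excess ylide, generated in the flask from the phosphonium bromide and KOt-Bu, copes with the α-quaternary ketone under forcing conditions and brings in C9; no stereocentre can epimerise because C5 is quaternary.

Step 7
Reactants: 11 (1R,2R,3R)-2,3-dimethyl-4-methylidene-3-(3-methylbut-2-en-1-yl)cyclohexan-1-ol; 12 angelic acid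
Product: 14 (1R,2R,3R)-2,3-dimethyl-4-methylidene-3-(3-methylbut-2-en-1-yl)cyclohexyl (2Z)-2-methylbut-2-enoate, via mixed anhydride 13 (not isolated)
Conditions: 12, 2,4,6-trichlorobenzoyl chloride, Et3N, toluene, rt; then 11, 75 °C
Reagents that add atoms: none
Why: Yamaguchi-type acylation through the mixed anhydride, run without a nucleophilic catalyst, esterifies the hindered equatorial C3 hydroxyl on a robust substrate without Z to E isomerisation of the angeloyl group.

Step 8
Reactants: 14 (1R,2R,3R)-2,3-dimethyl-4-methylidene-3-(3-methylbut-2-en-1-yl)cyclohexyl (2Z)-2-methylbut-2-enoate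
Product: 16 (1R,2R,3S,4R)-4-(hydroxymethyl)-2,3-dimethyl-3-(3-methylbut-2-en-1-yl)cyclohexyl (2Z)-2-methylbut-2-enoate, via alkylborane 15 (not isolated)
Conditions: 9-borabicyclo[3.3.1]nonane (9-BBN, 1.5 equiv), THF, 0 °C → rt; then 30% H2O2, 3 M aq NaOAc, 0 °C → rt
Reagents that add atoms: hydrogen peroxide (OO)
Why: hydroboration–oxidation with 9-BBN touches only the 1,1-disubstituted exocyclic alkene (the trisubstituted prenyl and the conjugated angelate are inert), and hydrogen is delivered to C10 from the face opposite the axial C5 methyl, which sets H-10 trans to the angular methyl.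

Step 9
Reactants: 16 (1R,2R,3S,4R)-4-(hydroxymethyl)-2,3-dimethyl-3-(3-methylbut-2-en-1-yl)cyclohexyl (2Z)-2-methylbut-2-enoate
Product: 17 (1R,2R,3S,4R)-4-(hydroxymethyl)-3-[2-(hydroxymethyl)-3-methylbut-3-en-1-yl]-2,3-dimethylcyclohexyl (2Z)-2-methylbut-2-enoate (both C7 epimers)
Conditions: (CH2O)n (3 equiv, cracked to CH2O in the flask), Me2AlCl (3.5 equiv), CH2Cl2, −78 → 0 °C; aq HCl work-up
Reagents that add atoms: formaldehyde (C=O)
Why: the Me2AlCl-promoted carbonyl-ene reaction of monomeric formaldehyde, released from paraformaldehyde by the Lewis acid, bonds C8 to the less substituted alkene carbon C7 and takes hydrogen from a methyl group, which creates the isopropenyl unit; C7 forms unselectively and is corrected in step 11.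

Step 10
Reactants: 17 (1R,2R,3S,4R)-4-(hydroxymethyl)-3-[2-(hydroxymethyl)-3-methylbut-3-en-1-yl]-2,3-dimethylcyclohexyl (2Z)-2-methylbut-2-enoate
Product: 18 (1R,2R,3R,4R)-4-formyl-3-(2-formyl-3-methylbut-3-en-1-yl)-2,3-dimethylcyclohexyl (2Z)-2-methylbut-2-enoate (both C7 epimers)
Conditions: Dess–Martin periodinane (3 equiv), NaHCO3, CH2Cl2, 0 °C → rt
Reagents that add atoms: none
Why: buffered Dess–Martin oxidation converts both primary alcohols into aldehydes under neutral conditions that neither epimerise C10 nor move the β,γ double bond into conjugation.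

Step 11
Reactants: 18 (1R,2R,3R,4R)-4-formyl-3-(2-formyl-3-methylbut-3-en-1-yl)-2,3-dimethylcyclohexyl (2Z)-2-methylbut-2-enoate
Product: 19 (1R,2R,4aR,5S,7S,8aR)-5-hydroxy-1,8a-dimethyl-6-oxo-7-(prop-1-en-2-yl)decahydronaphthalen-2-yl (2Z)-2-methylbut-2-enoate
Conditions: 2-(pentafluorophenyl)-6,7-dihydro-5H-pyrrolo[2,1-c][1,2,4]triazol-2-ium tetrafluoroborate (15 mol %), i-Pr2NEt (15 mol %), toluene, 40 °C
Reagents that add atoms: none
Why: Proposed new method: the triazolylidene should add to the less hindered C8 aldehyde (the C9 aldehyde sits on a ring carbon next to the quaternary C5) to give a Breslow-type acyl anion equivalent that attacks C9=O through a chair transition state with both tethers equatorial on ring A, so ring B closes trans-fused with the C9 oxygen equatorial (an axial one would clash with the angular methyl) and C8 emerges as the ketone, while the C7 centre equilibrates through the enol under the amine so that the epimer with equatorial isopropenyl is funnelled through; the closest known reaction type is the carbene-catalysed intramolecular crossed benzoin (acyloin) cyclisation of keto-aldehydes and of hexanedial to six-membered α-ketols.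

Step 12
Reactants: 19 (1R,2R,4aR,5S,7S,8aR)-5-hydroxy-1,8a-dimethyl-6-oxo-7-(prop-1-en-2-yl)decahydronaphthalen-2-yl (2Z)-2-methylbut-2-enoate; 20 (2E)-3-methylpent-2-enoic acid
Product: 21 (1R,2R,4aR,5S,7S,8aR)-1,8a-dimethyl-2-{[(2Z)-2-methylbut-2-enoyl]oxy}-6-oxo-7-(prop-1-en-2-yl)decahydronaphthalen-5-yl (2E)-3-methylpent-2-enoate (target)
Conditions: N,N′-dicyclohexylcarbodiimide (1.5 equiv), 4-(dimethylamino)pyridine (10 mol %), CH2Cl2, 0 °C
Reagents that add atoms: none
Why: Steglich esterification acylates the equatorial α-ketol hydroxyl at low temperature with retention at C9 and without moving the isopropenyl double bond into conjugation.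

**Compound list**

1 | 4-methoxy-3-methylphenol | COc1ccc(O)cc1C | starting material
2 | 4,4-dimethoxy-3-methylcyclohexa-2,5-dien-1-one | CC1=CC(=O)C=CC1(OC)OC | intermediate
3 | 4,4-dimethoxy-3-methylcyclohex-2-en-1-one | CC1=CC(=O)CCC1(OC)OC | intermediate
4 | (1R)-4,4-dimethoxy-3-methylcyclohex-2-en-1-ol | CC1=C[C@H](O)CCC1(OC)OC | intermediate (not isolated)
5 | (4R)-4-hydroxy-2-methylcyclohex-2-en-1-one | CC1=C[C@H](O)CCC1=O | intermediate
6 | (4R)-2-methyl-4-[(triethylsilyl)oxy]cyclohex-2-en-1-one | CC1=C[C@H](O[Si](CC)(CC)CC)CCC1=O | intermediate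
7 | 1-bromo-3-methylbut-2-ene (prenyl bromide) | CC(C)=CCBr | starting material
8 | lithium (3R,4R)-2,3-dimethyl-4-[(triethylsilyl)oxy]cyclohex-1-en-1-olate | [Li+].[O-]C1=C(C)[C@@H](C)[C@H](O[Si](CC)(CC)CC)CC1 | intermediate (not isolated)
9 | (2R,3R,4R)-2,3-dimethyl-2-(3-methylbut-2-en-1-yl)-4-[(triethylsilyl)oxy]cyclohexan-1-one | CC(C)=CC[C@]1(C)[C@@H](C)[C@H](O[Si](CC)(CC)CC)CCC1=O | intermediate (not isolated)
10 | (2R,3R,4R)-4-hydroxy-2,3-dimethyl-2-(3-methylbut-2-en-1-yl)cyclohexan-1-one | CC(C)=CC[C@]1(C)[C@@H](C)[C@H](O)CCC1=O | intermediate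
11 | (1R,2R,3R)-2,3-dimethyl-4-methylidene-3-(3-methylbut-2-en-1-yl)cyclohexan-1-ol | CC(C)=CC[C@]1(C)[C@@H](C)[C@H](O)CCC1=C | intermediate
12 | angelic acid, (2Z)-2-methylbut-2-enoic acid | C/C=C(/C)C(=O)O | starting material
13 | (2Z)-2-methylbut-2-enoic 2,4,6-trichlorobenzoic anhydride | C/C=C(/C)C(=O)OC(=O)c1c(Cl)cc(Cl)cc1Cl | intermediate (not isolated)
14 | (1R,2R,3R)-2,3-dimethyl-4-methylidene-3-(3-methylbut-2-en-1-yl)cyclohexyl (2Z)-2-methylbut-2-enoate | CC(C)=CC[C@]1(C)[C@@H](C)[C@H](OC(=O)/C(C)=C\C)CCC1=C | intermediate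
15 | (1R,2R,3S,4R)-4-[(9-borabicyclo[3.3.1]nonan-9-yl)methyl]-2,3-dimethyl-3-(3-methylbut-2-en-1-yl)cyclohexyl (2Z)-2-methylbut-2-enoate | CC(C)=CC[C@]1(C)[C@@H](C)[C@H](OC(=O)/C(C)=C\C)CC[C@H]1CB1C2CCCC1CCC2 | intermediate (not isolated)
16 | (1R,2R,3S,4R)-4-(hydroxymethyl)-2,3-dimethyl-3-(3-methylbut-2-en-1-yl)cyclohexyl (2Z)-2-methylbut-2-enoate | CC(C)=CC[C@]1(C)[C@@H](C)[C@H](OC(=O)/C(C)=C\C)CC[C@H]1CO | intermediate
17 | (1R,2R,3S,4R)-4-(hydroxymethyl)-3-[2-(hydroxymethyl)-3-methylbut-3-en-1-yl]-2,3-dimethylcyclohexyl (2Z)-2-methylbut-2-enoate, both epimers at the side-chain carbon C7 | C=C(C)C(CO)C[C@]1(C)[C@@H](C)[C@H](OC(=O)/C(C)=C\C)CC[C@H]1CO | intermediate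
18 | (1R,2R,3R,4R)-4-formyl-3-(2-formyl-3-methylbut-3-en-1-yl)-2,3-dimethylcyclohexyl (2Z)-2-methylbut-2-enoate, both epimers at the side-chain carbon C7 | C=C(C)C(C=O)C[C@]1(C)[C@@H](C)[C@H](OC(=O)/C(C)=C\C)CC[C@H]1C=O | intermediate
19 | (1R,2R,4aR,5S,7S,8aR)-5-hydroxy-1,8a-dimethyl-6-oxo-7-(prop-1-en-2-yl)decahydronaphthalen-2-yl (2Z)-2-methylbut-2-enoate | C=C(C)[C@@H]1C[C@]2(C)[C@@H](C)[C@H](OC(=O)/C(C)=C\C)CC[C@H]2[C@H](O)C1=O | intermediate
20 | (2E)-3-methylpent-2-enoic acid | CC/C(C)=C/C(=O)O | starting material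
21 | (1R,2R,4aR,5S,7S,8aR)-1,8a-dimethyl-2-{[(2Z)-2-methylbut-2-enoyl]oxy}-6-oxo-7-(prop-1-en-2-yl)decahydronaphthalen-5-yl (2E)-3-methylpent-2-enoate | C=C(C)[C@@H]1C[C@]2(C)[C@@H](C)[C@H](OC(=O)/C(C)=C\C)CC[C@H]2[C@H](OC(=O)/C=C(\C)CC)C1=O | target

**Step count and risks**

Total step count: 12. Longest linear sequence: 12 steps, from 1 to 21; the route has no side branch.

The three steps most likely to fail:

Step 11 (ring B closure). The wrong aldehyde may become the acyl anion, giving the 9-oxo-8-hydroxy isomer; the amine may trigger an intramolecular aldol to a cyclopentene carbaldehyde; the isopropenyl double bond may move into conjugation. The fallback sets out from 16 and comes back at 19, and fixes the regiochemistry by making C8 a nitrile. Silylation of 16 (TBSCl, imidazole) gives the C9 tert-butyldimethylsilyl ether F1. The Me2AlCl/(CH2O)n ene reaction then gives the C8 alcohol F2. One-pot oxidation with 2,2,6,6-tetramethylpiperidin-1-oxyl (cat.), PhI(OAc)2 and NH4OAc turns the alcohol into the α-isopropenyl nitrile F3. HF·pyridine frees the C9 alcohol to give hydroxy nitrile F4, and Dess–Martin oxidation gives the aldehyde nitrile F5. SmI2 (THF, t-BuOH, visible light, high dilution) generates the C9 ketyl, which adds to the nitrile carbon to give the α-hydroxy imine F6 (not isolated). Aqueous acid work-up hydrolyses F6 to 19. The ketone can then only arise at C8, and no amine base is present.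

Step 9 (ene reaction). The free C9 hydroxyl can form a hemiformal and an oxocarbenium ion that attacks the prenyl group (Prins-type ether); chloro-alcohol by-products can form; the Lewis acid may isomerise the angelate. The fallback sets out from 16 and comes back at 17. Ene-type allylic chlorination of the prenyl group (Ca(OCl)2, solid CO2, CH2Cl2/H2O) gives the secondary allylic chloride F7, which already carries the isopropenyl group. An indium-mediated Barbier reaction with aqueous formaldehyde (In powder, THF/H2O, rt) then bonds the more substituted allyl terminus C7 to formaldehyde and gives diol 17 under neutral, Lewis-acid-free conditions.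

Step 5 (conjugate addition and prenylation). The copper-containing enolate may alkylate slowly, alkylate on oxygen, or give poor selectivity at the quaternary centre. The fallback sets out from 6 and comes back at 10. The enolate 8 is trapped with the smaller and more reactive allyl bromide to give the allyl ketone silyl ether F8 (not isolated), and the acid work-up gives the allyl hydroxy ketone F9. Cross-metathesis of F9 with 2-methylbut-2-ene (neat, second-generation Grubbs catalyst RuCl2(=CHPh)(PCy3)(H2IMes), 40 °C) converts the allyl group into the prenyl group of 10.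

**Further compounds**

F1 | step 11 | (1R,2R,3S,4R)-4-{[(tert-butyldimethylsilyl)oxy]methyl}-2,3-dimethyl-3-(3-methylbut-2-en-1-yl)cyclohexyl (2Z)-2-methylbut-2-enoate | CC(C)=CC[C@]1(C)[C@@H](C)[C@H](OC(=O)/C(C)=C\C)CC[C@H]1CO[Si](C)(C)C(C)(C)C
F2 | step 11 | (1R,2R,3S,4R)-4-{[(tert-butyldimethylsilyl)oxy]methyl}-3-[2-(hydroxymethyl)-3-methylbut-3-en-1-yl]-2,3-dimethylcyclohexyl (2Z)-2-methylbut-2-enoate, both side-chain epimers | C=C(C)C(CO)C[C@]1(C)[C@@H](C)[C@H](OC(=O)/C(C)=C\C)CC[C@H]1CO[Si](C)(C)C(C)(C)C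
F3 | step 11 | (1R,2R,3S,4R)-4-{[(tert-butyldimethylsilyl)oxy]methyl}-3-(2-cyano-3-methylbut-3-en-1-yl)-2,3-dimethylcyclohexyl (2Z)-2-methylbut-2-enoate, both side-chain epimers | C=C(C)C(C#N)C[C@]1(C)[C@@H](C)[C@H](OC(=O)/C(C)=C\C)CC[C@H]1CO[Si](C)(C)C(C)(C)C
F4 | step 11 | (1R,2R,3S,4R)-3-(2-cyano-3-methylbut-3-en-1-yl)-4-(hydroxymethyl)-2,3-dimethylcyclohexyl (2Z)-2-methylbut-2-enoate, both side-chain epimers | C=C(C)C(C#N)C[C@]1(C)[C@@H](C)[C@H](OC(=O)/C(C)=C\C)CC[C@H]1CO
F5 | step 11 | (1R,2R,3R,4R)-3-(2-cyano-3-methylbut-3-en-1-yl)-4-formyl-2,3-dimethylcyclohexyl (2Z)-2-methylbut-2-enoate, both side-chain epimers | C=C(C)C(C#N)C[C@]1(C)[C@@H](C)[C@H](OC(=O)/C(C)=C\C)CC[C@H]1C=O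
F6 | step 11 | (1R,2R,4aR,5S,7S,8aR)-5-hydroxy-6-imino-1,8a-dimethyl-7-(prop-1-en-2-yl)decahydronaphthalen-2-yl (2Z)-2-methylbut-2-enoate | C=C(C)[C@@H]1C[C@]2(C)[C@@H](C)[C@H](OC(=O)/C(C)=C\C)CC[C@H]2[C@H](O)C1=N
F7 | step 9 | (1R,2R,3S,4R)-3-(2-chloro-3-methylbut-3-en-1-yl)-4-(hydroxymethyl)-2,3-dimethylcyclohexyl (2Z)-2-methylbut-2-enoate, both side-chain epimers | C=C(C)C(Cl)C[C@]1(C)[C@@H](C)[C@H](OC(=O)/C(C)=C\C)CC[C@H]1CO
F8 | step 5 | (2R,3R,4R)-2,3-dimethyl-2-(prop-2-en-1-yl)-4-[(triethylsilyl)oxy]cyclohexan-1-one | C=CC[C@]1(C)[C@@H](C)[C@H](O[Si](CC)(CC)CC)CCC1=O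
F9 | step 5 | (2R,3R,4R)-4-hydroxy-2,3-dimethyl-2-(prop-2-en-1-yl)cyclohexan-1-one | C=CC[C@]1(C)[C@@H](C)[C@H](O)CCC1=O
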